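Rank these flasks by target at 25 min, and state the values for the first and the last.

all flasks: free catalyst 1 mol%
- amber: starting material 0.14 M; reagent 1.1 equiv; run made earlier
- teal: starting material 1.8 M; reagent 1.1 equiv; run made earlier
- east: starting material 0.80 M; reagent 1.10 equiv; time 25 min
- north: starting material 0.40 M; reagent 1.10 equiv; time 25 min
- south: starting material 0.20 M; reagent 1.10 equiv; time 25 min
- west: starting material 0.12 M; reagent 1.10 equiv; time 25 min
- north-west: starting material 1.5 M; reagent 1.10 equiv; time 25 min
- north-east: starting material 0.60 M; reagent 1.10 equiv; time 25 min

| run | time / min | target / % |
|---|---|---|
| amber | 1.33 | 1 |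
| amber | 3.00 | 3 |
| amber | 8.00 | 6 |
| amber | 20.0 | 12 |
| teal | 4.00 | 7 |
| teal | 8.00 | 15 |
| teal | 12.0 | 21 |
| teal | 20.0 | 39 |

(standard deviation of a reading: 2 percentage points)

* ranking by amount of target, in percent of the starting material charged, from high to low, at 25 min (east / north / south / west / north-west / north-east)
* the amount of target, in percent of the starting material charged of the flask you put first, at 25 min
* the amount of target, in percent of the starting material charged of the flask you put last, at 25 min

- steps thought possible: catalyst intermediate A -> released group + catalyst intermediate B; catalyst intermediate C -> catalyst intermediate D; starting material + catalyst intermediate B <-> catalyst intermediate C; catalyst intermediate D <-> free catalyst + target; reagent + free catalyst -> catalyst intermediate A; reagent -> decomposition product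

Keep the ledger on starting material, the limiting reagent, since reagent is charged at 1.10 equiv. Enter each mole charged as free, as bound on catalyst intermediate C or D, or as target. The bound entry cannot pass the loading of 1 mol%, so drop it; free is then charge less target, and the books close to within that loading. At this loading, each percent of target is one turnover of the catalyst, so divide target by time and loading to get the mean turnover rate. The last readings give 0.600 min⁻¹ for amber and 1.95 min⁻¹ for teal.

Now replace each curve by its mean: the mean of charge and final free amount is 0.132 M for amber and 1.45 M for teal. Concentration rises by a factor of 11.0 but rate by only 3.25, so fit a bending curve, rate = ceiling × c/(K + c), through both points. This gives K = 0.420 M, the half-saturation concentration, the mean concentration of starting material at which the mean turnover rate is half its ceiling. The ceiling is 2.52 min⁻¹. Both are readings and carry their scatter.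

Reckon north-west: the charge alone gives 49.1%, which puts the mean at 1.13 M, and that gives 45.9%. Check the error: the rates at charge and end average 1.81 min⁻¹, against 1.83 min⁻¹ at the mean, a gap worth 0.57 percentage points against a scatter of 2 points. West, at a mean of 0.112 M, gives 13.2%. Percent target climbs with mean concentration on this curve, so my order follows the charge.

The forecast gives north-west > east > north-east > north > south > west, with 46% first and 15% last: “Percent yield therefore increases steadily with concentration”. It shares my order and top value, but my west is lower than its 15%.

The flasks give north-west > east > north-east > north > south > west, with 44.2% first and 17.7% last.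

    catalyst intermediate A → released group + catalyst intermediate B (k = 0.140 s⁻¹)
    catalyst intermediate C → catalyst intermediate D (k = 0.0960 s⁻¹)
    starting material + catalyst intermediate B ⇌ catalyst intermediate C (K = 3.50 M⁻¹, k = 0.350 M⁻¹ s⁻¹)
    catalyst intermediate D ⇌ free catalyst + target (K = 0.0440 M, k = 0.130 s⁻¹)
    reagent + free catalyst → catalyst intermediate A (k = 2.20 M⁻¹ s⁻¹)
    reagent → decomposition product (k = 1.00 × 10⁻⁶ s⁻¹)

North-west's 44.2% is a mean rate of 1.77 min⁻¹, against 1.83 min⁻¹ from K. North-west stands at that value because the run is short: ten times as long gives 100%, while sparing the reagent gives 45.3%, so reagent consumption is not the reason. For a neighbouring flask at 0.60 M, K gives a mean of 0.489 M and 33.8% target. The computed flask gives 36.7%.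

(All runs are calculated with constants of no real substance, and the scatter is random.)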